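Early times came first, so I started from the opening hours of Sunday's run, which is the very flask asked about, and set Tuesday's earlier run beside it.

| flask | starting material | second substrate | coupling partner | free catalyst | temperature | remark | time |
|---|---|---|---|---|---|---|---|
| Sunday's | 0.050 M | 0.050 M | 0.125 M | 7 mM | 25 °C | the very flask that is asked about, followed so far |  |
| Tuesday's | 0.050 M | 0.10 M | 0.125 M | 7 mM | 20 °C | run made earlier |  |
| flask | 0.050 M | 0.0500 M | 0.125 M | 7.0 mM | 25 °C |  | 6.0 d |

| run | time / h | target / % |
|---|---|---|
| Sunday's | 10.0 | 17.2 |
| Sunday's | 20.0 | 21.7 |
| Sunday's | 50.0 | 29.7 |
| Sunday's | 120 | 28.2 |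
| Tuesday's | 2.00 | 3.4 |
| Tuesday's | 5.00 | 4.1 |
| Tuesday's | 10.0 | 8.8 |
| Tuesday's | 15.0 | 10.3 |

(scatter of a reading: 1 percentage point)

- midnight: at 6.0 d raise the temperature by 25 K, then wait 40 h
- dawn: at 6.0 d add free catalyst, 50.0% of the amount charged, then wait 40 h
- dusk: at 6.0 d take out 90% of the target then present, then wait 40 h
- autumn: change nothing and wait 40 h more
- winter: at 6.0 d add coupling partner, 50.0% of the amount charged, then wait 40 h

- what is taken out of target is counted as made
- additions bring no volume worth counting

- target, in percent of the starting material first charged, at 6.0 d
- the option that brings most further target ("none" if no option brings more than 2 percentage points) (midnight / dawn / dusk / autumn / winter / none)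
- target present, with what was taken out counted in, in percent of the starting material first charged, after dawn
- target present, with what was taken out counted in, in percent of the starting material first charged, after winter

In Sunday's flask the target climbed fast and then stood: 29.7% and 28.2% differ by about the scatter, so I took a plateau of 28.9%. That is 14.5 mM of target, with the coupling partner charged at 0.125 M and 71.1% of the starting material not turned into target. I therefore read the stop as catalyst lost, though that was a reading and no proof. The gap to the plateau at 20.0 h gave a time constant of 14.4 h. Taking the whole catalyst charge as lost on that same constant, I reckoned target early on at 1.00 mM/h and the loss of catalyst at 0.485 mM/h. Dividing the two removes time and leaves the turnover number, the target made per catalyst lost: 2.07.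

Since 6.0 d is long against that constant, I expected the plateau at 6.0 d. Dawn adds 3.50 mM of catalyst, which at this turnover makes 14 percentage points more, so I committed to dawn at 43.4%. The other options add no catalyst, so I expected winter to stay at the plateau.

The weak link was carrying that turnover over to a used flask. Tuesday's run, at 20 °C against 25 °C and with twice the second substrate, had reached about half of Sunday's target at 10.0 h. I could not separate the two changes. But if second substrate costs catalyst and is itself used, fresh catalyst should turn over more in the used flask, so I let my error run upward too.

The forecast gave 29% (27% to 31%) for now, dawn as best, 38% (29% to 43%) after dawn and 29.5% (27.5% to 35%) after winter. Its ground for dawn was “Fresh catalyst at half the charge should give about half the log-conversion”, and its figure stood lower than mine.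

The flask gave 30.4%, with dawn best at 17 points, 47.1% after dawn and 30.5% after winter.

    starting material + free catalyst ⇌ catalyst intermediate A (K = 36.0 /M, k = 60.0 /M/h, Ea = 65.0 kJ/mol, ΔH = −29.0 kJ/mol)
    coupling partner + catalyst intermediate A → free catalyst + target (k = 4.00 /M/h, Ea = 69.0 kJ/mol)
    second substrate + free catalyst ⇌ catalyst intermediate B (K = 11.0 /M, k = 540 /M/h, Ea = 39.0 kJ/mol, ΔH = 12.0 kJ/mol)
    coupling partner + catalyst intermediate B → free catalyst + second product (k = 14.0 /M/h, Ea = 76.0 kJ/mol)
    second substrate + catalyst intermediate A → spent catalyst (k = 5.70 /M/h, Ea = 76.0 kJ/mol)
    (constants at 25 °C)

Besides stepping back to starting material and free catalyst, catalyst intermediate A went to target or to spent catalyst, and the ratio of those two rates, free of time, was 1.75 at the charges and 2.76 with what was left at 6.0 d. Between them lay the target made per catalyst charged in the asked flask, 2.17, and the further target per catalyst added at dawn, 2.38. In the neighbour with 0.013 M of starting material, my 2.07 on 7.0 mM of catalyst offered 14.5 mM of target, more than that charge, so starting material should be the limiting reagent. At 144 h that neighbour gave 77.3% of target, with 0.553% of the starting material charged, 0.174% of the second substrate charged and 58.9% of the catalyst charged standing as free catalyst.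

All runs were computed with made-up constants.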